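I wanted to know what this flask holds at its time of looking, and which remedy adds target to it.

in all of them: temperature 80 °C
- spring: starting material 0.050 M; partner 0.10 M; the very flask that is asked about, followed so far
- summer: starting material 0.034 M; partner 0.10 M; run made earlier
- flask: starting material 0.050 M; partner 0.100 M; time 5.0 h

- spring (time / min: target / %): 60.0: 42; 120: 41; 180: 38; 240: 41; 300: 40
- summer (time / min: target / %): 1.00: 0; 3.00: 10; 6.00: 20; 8.00: 25; 12.0: 38

(each reading ± 1.5 percentage points)

- ochre: change nothing and wait 10 h more
- grey: at 5.0 h raise the temperature by 15 K, then wait 10 h
- blue: at 5.0 h take out 90% of the target then present, then wait 10 h
- violet: at 5.0 h add partner, 100% of the amount charged, then wait 10 h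

1. target, in percent of the starting material first charged, at 5.0 h
2. the remedy with the largest gain of target, or "none" below 2 percentage points (ochre / grey / blue / violet / none)
3. target present, with what was taken out counted in, in percent of the starting material first charged, after grey
4. target present, with what was taken out counted in, in percent of the starting material first charged, after violet

- what is taken out of target is counted as made
- the numbers in the tables scatter with a standard deviation of 1.5 percentage points
- the earlier runs do not show what temperature does; that part of a forecast is a guess
- additions bring no volume worth counting

- The spring run is this flask followed so far, and its readings stayed flat, so I froze them at their mean, 40.4%, and took that as the answer at 5.0 h.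
- That mean is [target] = 0.02020 M. Divided by the [partner] charged, it gives the partner yield, the target made per partner charged: 20.2%.
- I supposed that partner, despite its 2.00 equivalents, was the limiting reagent, and that the other 79.8% of it went somewhere other than target.
- The summer run made target at about 0.001077 M min⁻¹, so at that pace the spring amount takes 18.8 min, less than the 60.0 min of the first flat reading.
- On that estimate, a partner dose gives its 0.0202 M of target in less time than 5.0 h, so I expected nothing from waiting or from taking target out. For heat I guessed the same, since no run shows temperature, and kept the target at the plateau.
- Violet adds a fresh dose of 0.100 M, and at the same yield that gains 40 percentage points. This is less than the 59.6% of the charge not yet target, so I committed to violet and 80.8%.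
- The weak link was the supposition about partner, so I tried it on the summer run. There the same yield gives an estimated end value of 59.4%, above the last reading of 38%, so the summer run, still climbing at that reading, did not contradict the supposition, though it did not test it either.
- The forecast, which parted from my reckoning on violet, gave 40.4% now, none as best, 40% after grey and 40.5% after violet, saying: “Waiting, removing target or adding partner should therefore gain nothing.”
- The flask gave 42.0% at 5.0 h, 42.0% after grey and 89.2% after violet, a gain of 47 points, so the best remedy was violet.

    starting material → open intermediate (k = 0.130 min⁻¹, Ea = 112 kJ mol⁻¹)
    partner → second intermediate (k = 0.430 min⁻¹, Ea = 112 kJ mol⁻¹)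
    open intermediate + second intermediate → target (k = 8.00 L mol⁻¹ min⁻¹, Ea = 65.0 kJ mol⁻¹)
    2 second intermediate → homo product (k = 12.0 L mol⁻¹ min⁻¹, Ea = 70.0 kJ mol⁻¹)
    starting material + open intermediate → side product (k = 0.100 L mol⁻¹ min⁻¹, Ea = 87.0 kJ mol⁻¹)
    (constants at 80 °C)

- At 300 min the flask had 0% of its partner left, while 55.8% of the starting material stood as open intermediate.
- The flask's own partner yield came to 21.0%. Carried to the neighbour flask with 0.025 M of partner, my 20.2% gave 10.1% target, but that neighbour flask held 23.1%, a partner yield of 46.3%.

(The numbers in the tables stem from a simulated flask with constants of no real substance; the scatter is artificial.)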